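The Z charged stays in the closed flask in one form or another, so its forms sum to 100 percent. In the autumn run, which is this same flask followed so far, the readings of Z, X and G at 3.00 min leave 41.0% unseen.

in all of them: Z 45 mM; D 49.5 mM

| flask | remark | time |
|---|---|---|
| autumn | the very flask that is asked about, followed so far |  |
| flask |  | 15 min |

autumn run (percent of the Z charged)

| time / min | Z / % | X / % | G / % |
|---|---|---|---|
| 0.250 | 54 | 14 | 6 |
| 0.417 | 41 | 16 | 10 |
| 0.833 | 33 | 16 | 16 |
| 1.50 | 30 | 11 | 24 |
| 3.00 | 25 | 10 | 24 |

(each reading ± 1.5 percentage points)

- what has gone from Z into another species counts as reacted, even if it can come back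
- the reaction counts as stopped when no species that holds the Z changes by six tenths of a point or more over the second half of the time

- why nothing more happens at 15 min, or that something still does (it is still moving / D has run out first / all of Z has reacted / forward and back rates have come level)
- share of the Z used up at 15 min
- X at 15 min, in percent of the Z charged
- G at 15 min, in percent of the Z charged
- Q at 15 min, in percent of the Z charged

Two times are set against each other here: the time the flask needs to close on its plateau, and the 15 min allowed. The first is read from Z. Its gap above the last reading shrinks from 29 percentage points at 0.250 min to 8 points at 0.833 min, which gives a half-life of 0.314 min, a reading that carries the scatter. The allowed time holds 47.8 of these; this count of relaxation half-lives in the time allowed is the turnover count. The allowed time is far longer than the half-life, so my reckoning puts the flask on its plateau. If X took one D, G two, and each part of the unseen remainder one, D at 3.00 min still stands at 11.0% of the Z charged, so I read the plateau as a balance.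

The forecast says forward and back rates have come level, with 77% of Z used, X 9.5%, G 26% and Q 41.5%: “Depletion alone would not cause this, so back reaction is likely.”

The simulation gives forward and back rates have come level, with 71.5% of Z used, X 9.30%, G 25.3% and Q 5.58%.

    Z ⇌ E (K = 1.10, k = 0.0230 s⁻¹)
    X ⇌ Q (K = 0.600, k = 0.210 s⁻¹)
    X + D ⇌ J + G (K = 4.00, k = 1.00 M⁻¹ s⁻¹)
    Z + D ⇌ J + X (K = 0.480, k = 0.670 M⁻¹ s⁻¹)

The forecast's Q stands 36 points too high, and beside Q the flask holds E at 31.3%. Over the second half of the time, 23.9 of those half-lives, the shares change by 0 points. The neighbour charged with 120 mM of D was not followed in time, so its count of 47.8 for the same 15 min borrows the half-life read in the autumn run, and that neighbour ends with G at 50.6%.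

The earlier runs and the new flask were generated by integration with made-up constants; the scatter is artificial.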